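The constants stand for no real mixture; the run is a simulation.

Counted by the substrate in it, the outlet of the autumn tank carries 0.11 M, and that sum is the invariant on which a ledger has to close.

    substrate + partner → intermediate + by-product (k1 = 0.065 /M/h)
    intermediate ⇌ target (K2 = 1.6, k2 = 0.037 /h)
    intermediate ⇌ isomer of the product (K3 = 74, k3 = 0.0059 /h)
    substrate + target → side product (k4 = 0.069 /M/h)
    substrate ⇌ dormant form (K5 = 0.46, k5 = 0.047 /h)

| setting | noon | autumn | winter | dusk |
|---|---|---|---|---|
| substrate | 0.11 M | 0.11 M | 0.11 M | 0.11 M |
| partner | 0.143 M (fed, over 20.0 d) | 0.143 M | 0.143 M | 0.143 M |
| time | 25 d |  | 25 d |  |
| remark | all but partner at the start; partner goes in evenly over 20.0 d, the run ends at 25 d | one stirred flow tank at steady state, fed with the mixture as stated, mean residence time 25 d | a closed flask charged with all of it at once and left for 25 d | one stirred flow tank at steady state, fed with the mixture as stated, mean residence time 125 d |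

- the set-up with the highest share of target in all that became target or isomer of the product or side product, at the outlet or at the end ("none" if the first two lie within 2 percentage points) (noon / autumn / winter / dusk / none)
- share of target in all that became target or isomer of the product or side product, at the outlet or at the end, noon
- share of target in all that became target or isomer of the product or side product, at the outlet or at the end, autumn
- share of target in all that became target or isomer of the product or side product, at the outlet or at the end, winter
- share of target in all that became target or isomer of the product or side product, at the outlet or at the end, dusk

- a species is counted by the substrate in it: one side product counts as two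
- the stated concentrations are those of everything mixed, before any reaction; amounts are the same in each set-up
- the feed brings no volume worth counting
- run time (noon): 25 d

Substrate is the limiting reagent, with 0.11 M charged against 0.143 M of partner. Intermediate and target form a pre-equilibrium in which target holds 61.5% of the pair. Isomer of the product forms from the intermediate, so the pair drains with a leak time, the mean time a unit of the pair lasts against step 3, of 18.4 d. Step 2 relaxes in 16.6 h, far shorter than the leak time, so the pair can be counted as one.

Survival against the leak then ranks the set-ups. In a closed flask it falls exponentially with age, and in a stirred tank it is one over one plus residence time per leak time. Noon, with the pair dated from the middle of the feed, keeps 0.442. The autumn tank keeps 0.423, winter, given the whole 25 d, keeps 0.256, and dusk keeps 0.128. That puts noon first, though narrowly.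

The autumn ledger takes two rounds. With no side product, step 1 passes 0.0720 M, free substrate being 68.5% of its pool with dormant form, which exchanges far faster than the tank turns over. Target is 0.261 of what passes, and step 4 then consumes 0.0158 M of substrate. Putting that loss back, step 1 passes 0.0639 M and step 4 takes 0.0117 M. The books read: target 0.0136 M, intermediate 0.00851 M, isomer of the product 0.0301 M, side product, counted double, 0.0234 M, and substrate with dormant form 0.0344 M. The autumn selectivity for target comes to 20.3%.

The forecast names noon, with 23.1% at noon, 19.1% in autumn, 17% in winter and 7.4% at dusk. Of noon it says: “dosing partner delays conversion, so there is less time for isomer”. Its autumn figure stands lower than the ledger's.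

The simulation puts noon first with 23.6%, then autumn 19.1%, winter 17.0% and dusk 7.37%. Target at the autumn outlet amounts to 12.0% of the substrate charged. At three times the residence time, survival in the autumn tank drops to 0.197, which scales 19.1% down to 8.90%, and that tank gives 10.1%. Left for 250 d, or 13.6 leak times, the noon flask gives 1.37%, less than the winter flask's 1.45%.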